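A direct plan would take the stereocentre from (R)-linalool A1 and build the benzene ring last.
A1 would be O-silylated, hydroborated, oxidised, ethynylated and oxidised again to ynone A2; a Diels–Alder reaction of A2 with silyloxyfuran A3 and opening of the oxygen bridge would give arene A4, and fluoride would free the target.
Its weakest steps would be:
- the five-step change of the vinyl group of A1 into the ynone of A2, which is protection and redox traffic that adds only two carbons;
- the furan–ynone cycloaddition with aromatisation, which has no close precedent for this pair, needs a labile diene A3 made separately and a polymerisable ynone, and rests its regiochemistry on orbital arguments;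
- the final removal of two different silyl groups with HF·pyridine, on a tertiary aldol that can cleave by retro-aldol, dehydrate to a chromanone or close a cyclic ether onto the alkene.

**Retrosynthetic overview**
- Key disconnection: the bond between arene C1 and the ketone carbon, formed by a 1,3 O→C acyl shift (anionic Fries rearrangement) from the phenol oxygen at C2.
- Feature used: in the target ring the acyl group (C1) is ortho to OH (C2), para to Br (C4) and meta to the second OH (C5). This is 2,5-dibromohydroquinone with one Br replaced by the acyl group of an ester on the neighbouring oxygen, so one Br is trigger and leaving group and the other stays.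
- Precursor: the C2-symmetric bis-ester of commercial 2,5-dibromohydroquinone with (R)-3-hydroxy-3,7-dimethyloct-6-enoic acid, itself two steps from (R)-linalool. The stereocentre comes from the chiral pool and no bond to it is ever broken.
- Rings: the benzene ring is bought, not built, and no ring is closed anywhere. The second ester protects the C5 oxygen and is cleaved at the end.
- The design needs no ynone, no furan diene and no fluoride: the cycloaddition is replaced by a rearrangement whose regiochemistry is fixed by ipso substitution and symmetry.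

Key step: step 5

Assumption: commercial (R)-(−)-linalool of high enantiomeric purity is used; since no step breaks a bond at its carbinol carbon, this purity should be carried into the target unchanged.

Step 1
Reactants: 1 (R)-(−)-linalool [(R)-3,7-dimethylocta-1,6-dien-3-ol]
Product: 3 (R)-3,7-dimethyloct-6-ene-1,3-diol, via B-alkyl-9-BBN adduct 2 (not isolated)
Conditions: 9-BBN (0.5 M in THF, 2.2 equiv), 0 → 23 °C; then 3 M aq. NaOH, 30% H2O2, 0 → 23 °C
Reagents that add atoms: hydrogen peroxide, OO (supplies the oxygen of the new primary hydroxyl; the boron unit of 9-BBN, B1C2CCCC1CCC2, stays only in 2)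
Why: Brown hydroboration–oxidation: the bulky 9-BBN should add to the monosubstituted vinyl group much faster than to the trisubstituted C6=C7 alkene and place boron on the terminal carbon (the second equivalent covers B–H lost to the tertiary hydroxyl), and alkaline peroxide then replaces boron by hydroxyl without touching any bond at C3, so the (R) configuration is carried over.

Step 2
Reactants: 3 (R)-3,7-dimethyloct-6-ene-1,3-diol
Product: 5 (R)-3-hydroxy-3,7-dimethyloct-6-enoic acid, via hydroxy aldehyde 4 (not isolated)
Conditions: TEMPO (0.2 equiv), PhI(OAc)2 (2.2 equiv), MeCN/pH 7 phosphate buffer (1:1), 0 → 23 °C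
Reagents that add atoms: water, O (supplies the second oxygen of the carboxyl group)
Why: Oxoammonium (TEMPO/PhI(OAc)2) oxidation in buffered aqueous acetonitrile should take the primary alcohol through aldehyde 4 and its hydrate to the carboxylic acid while leaving the tertiary alcohol (no α-hydrogen) and the trisubstituted alkene untouched, and the near-neutral medium avoids acid-induced cyclisation of the hydroxy alkene.

Step 3
Reactants: 5 (R)-3-hydroxy-3,7-dimethyloct-6-enoic acid (2.3 equiv); 6 2,5-dibromobenzene-1,4-diol (2,5-dibromohydroquinone)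
Product: 7 2,5-dibromo-1,4-phenylene bis[(R)-3-hydroxy-3,7-dimethyloct-6-enoate]
Conditions: DIC (2.5 equiv), DMAP (0.2 equiv), CH2Cl2, 0 → 23 °C
Reagents that add atoms: none
Why: Steglich esterification: the N-acylpyridinium formed from the O-acylisourea should acylate the acidic phenol oxygens far faster than the tertiary hydroxyl, both phenols are meant to react so that no mono/di selectivity is needed, and the stereocentres are not involved.

Step 4
Reactants: 7 2,5-dibromo-1,4-phenylene bis[(R)-3-hydroxy-3,7-dimethyloct-6-enoate]
Product: 8 2,5-dibromo-1,4-phenylene bis[(R)-3,7-dimethyl-3-(trimethylsilyloxy)oct-6-enoate]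
Conditions: TMSOTf (2.6 equiv), 2,6-lutidine (4 equiv), CH2Cl2, −78 → −20 °C; cold aq. NaHCO3
Reagents that add atoms: trimethylsilyl triflate, C[Si](C)(C)OS(=O)(=O)C(F)(F)F
Why: O-Silylation with a silyl triflate and 2,6-lutidine is the standard way to cap hindered tertiary alcohols, runs cold and buffered so that neither the tertiary C–O bond ionises nor the aryl esters are enolised, and gives tertiary trimethylsilyl ethers that should survive chromatography on neutralised silica.

Step 5
Reactants: 8 2,5-dibromo-1,4-phenylene bis[(R)-3,7-dimethyl-3-(trimethylsilyloxy)oct-6-enoate]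
Product: 11 2-bromo-4-hydroxy-5-[(R)-3,7-dimethyl-3-(trimethylsilyloxy)oct-6-enoyl]phenyl (R)-3,7-dimethyl-3-(trimethylsilyloxy)oct-6-enoate, via aryllithium 9 (not isolated), via lithium phenoxide 10 (not isolated)
Conditions: n-BuLi (1.0 equiv, slow addition), THF/Et2O/pentane (4:1:1), −100 °C; AcOH (1.5 equiv) in THF, −100 → 0 °C
Reagents that add atoms: none
Why: Bromine–lithium exchange at one of the two equivalent C–Br bonds of C2-symmetric 8 gives aryllithium 9, whose carbanion attacks the carbonyl of the ester on the neighbouring oxygen through a transient four-membered tetrahedral intermediate and collapses to ketone phenoxide 10, so that the acyl group moves from oxygen to carbon (1,3 O→C shift) and the aryl–C(=O) bond of the target is formed. The closest known reaction type is this very one, the anionic Fries rearrangement of o-bromoaryl and o-iodoaryl esters triggered by halogen–metal exchange, a known entry to o-hydroxyaryl ketones that is here applied to a doubly acylated dibromohydroquinone. No ring is closed for good and no stereocentre is formed; the two (R) carbinol carbons are spectators as trimethylsilyl ethers. Regiochemistry is fixed by ipso substitution: the acyl group can only arrive at the carbon that held bromine, which is ortho to the oxygen it leaves, para to the surviving bromine and meta to the second oxygen, and by symmetry the result is the same whichever bromine reacts. Mono-exchange should be secured by one equivalent of n-BuLi added slowly to the neutral, electron-poor diester, because 10 is an electron-rich lithium phenoxide that should exchange its remaining bromine more slowly. Chemoselectivity rests on exchange at −100 °C being faster than addition of n-BuLi to an ester carbonyl or α-deprotonation, on the silyl caps that prevent alkoxide-driven β-lactone formation and retro-aldol cleavage, and on the second ester, which protects the para oxygen and is removed in step 6.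

Step 6
Reactants: 11 2-bromo-4-hydroxy-5-[(R)-3,7-dimethyl-3-(trimethylsilyloxy)oct-6-enoyl]phenyl (R)-3,7-dimethyl-3-(trimethylsilyloxy)oct-6-enoate
Product: 13 (R)-1-(4-bromo-2,5-dihydroxyphenyl)-3-hydroxy-3,7-dimethyloct-6-en-1-one (CNP0227808.2), via monosilyl ether 12 (not isolated)
Conditions: K2CO3 (0.2 equiv), MeOH, 0 °C; then citric acid (0.5 equiv), MeOH/H2O (10:1), 23 °C
Reagents that add atoms: none
Why: Base-catalysed transesterification (methanolysis) of the activated aryl ester is followed by mild acid-catalysed methanolysis of the trimethylsilyl ethers: the silyl cap stays on during the basic stage so that no tertiary alkoxide is available for retro-aldol cleavage, citric acid is too weak to dehydrate the tertiary alcohol or protonate the alkene, and no bond at the stereocentre is broken, so 13 keeps the (R) configuration.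

**Compound list**
1 | (R)-(−)-linalool | CC(C)=CCC[C@@](C)(O)C=C | starting material
2 | 9-[(S)-3-hydroxy-3,7-dimethyloct-6-en-1-yl]-9-borabicyclo[3.3.1]nonane (same spatial arrangement as 1; the descriptor reads S only because CH2CH2B ranks below the homoprenyl chain) | CC(C)=CCC[C@@](C)(O)CCB1C2CCCC1CCC2 | intermediate (not isolated)
3 | (R)-3,7-dimethyloct-6-ene-1,3-diol | CC(C)=CCC[C@@](C)(O)CCO | intermediate
4 | (R)-3-hydroxy-3,7-dimethyloct-6-enal | CC(C)=CCC[C@@](C)(O)CC=O | intermediate (not isolated)
5 | (R)-3-hydroxy-3,7-dimethyloct-6-enoic acid | CC(C)=CCC[C@@](C)(O)CC(=O)O | intermediate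
6 | 2,5-dibromobenzene-1,4-diol | Oc1cc(Br)c(O)cc1Br | starting material
7 | 2,5-dibromo-1,4-phenylene bis[(R)-3-hydroxy-3,7-dimethyloct-6-enoate] | CC(C)=CCC[C@@](C)(O)CC(=O)Oc1cc(Br)c(OC(=O)C[C@](C)(O)CCC=C(C)C)cc1Br | intermediate
8 | 2,5-dibromo-1,4-phenylene bis[(R)-3,7-dimethyl-3-(trimethylsilyloxy)oct-6-enoate] | CC(C)=CCC[C@@](C)(O[Si](C)(C)C)CC(=O)Oc1cc(Br)c(OC(=O)C[C@](C)(O[Si](C)(C)C)CCC=C(C)C)cc1Br | intermediate
9 | [4-bromo-2,5-bis{[(R)-3,7-dimethyl-3-(trimethylsilyloxy)oct-6-enoyl]oxy}phenyl]lithium | CC(C)=CCC[C@@](C)(O[Si](C)(C)C)CC(=O)Oc1cc(Br)c(OC(=O)C[C@](C)(O[Si](C)(C)C)CCC=C(C)C)cc1[Li] | intermediate (not isolated)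
10 | lithium 5-bromo-2-[(R)-3,7-dimethyl-3-(trimethylsilyloxy)oct-6-enoyl]-4-{[(R)-3,7-dimethyl-3-(trimethylsilyloxy)oct-6-enoyl]oxy}phenolate | CC(C)=CCC[C@@](C)(O[Si](C)(C)C)CC(=O)c1cc(OC(=O)C[C@](C)(O[Si](C)(C)C)CCC=C(C)C)c(Br)cc1O[Li] | intermediate (not isolated)
11 | 2-bromo-4-hydroxy-5-[(R)-3,7-dimethyl-3-(trimethylsilyloxy)oct-6-enoyl]phenyl (R)-3,7-dimethyl-3-(trimethylsilyloxy)oct-6-enoate | CC(C)=CCC[C@@](C)(O[Si](C)(C)C)CC(=O)c1cc(OC(=O)C[C@](C)(O[Si](C)(C)C)CCC=C(C)C)c(Br)cc1O | intermediate
12 | (R)-1-(4-bromo-2,5-dihydroxyphenyl)-3,7-dimethyl-3-(trimethylsilyloxy)oct-6-en-1-one | CC(C)=CCC[C@@](C)(O[Si](C)(C)C)CC(=O)c1cc(O)c(Br)cc1O | intermediate (not isolated)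
13 | (R)-1-(4-bromo-2,5-dihydroxyphenyl)-3-hydroxy-3,7-dimethyloct-6-en-1-one (CNP0227808.2) | CC(C)=CCC[C@@](C)(O)CC(=O)c1cc(O)c(Br)cc1O | target

Total step count: 6. Longest linear sequence: 6 steps (from 1).

**Steps most likely to fail**

1. Step 5 (exchange and acyl shift). What may go wrong is a second bromine–lithium exchange with a second acyl shift and loss of the remaining bromine, addition of n-BuLi to an ester carbonyl, or acyl transfer between molecules. The fallback replaces the rearrangement by intermolecular acylation of a separately made aryllithium; it sets out from 5 and 6 and comes back at 13.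
   - Acid 5 would be condensed with MeNHOMe·HCl (DIC, i-Pr2NEt, CH2Cl2) to (R)-3-hydroxy-N-methoxy-N,3,7-trimethyloct-6-enamide F1.
   - F1 would be silylated (TMSOTf, 2,6-lutidine) to (R)-N-methoxy-N,3,7-trimethyl-3-(trimethylsilyloxy)oct-6-enamide F2.
   - Diol 6 would be silylated (TBSCl, imidazole, DMF) to 1,4-dibromo-2,5-bis(tert-butyldimethylsilyloxy)benzene F3.
   - One bromine–lithium exchange (n-BuLi, 1.0 equiv, THF, −78 °C) would give [4-bromo-2,5-bis(tert-butyldimethylsilyloxy)phenyl]lithium F4.
   - Addition of F4 to F2 (Weinreb ketone synthesis, kept at −78 °C to outrun silyl migration from oxygen to carbon) would give (R)-1-[4-bromo-2,5-bis(tert-butyldimethylsilyloxy)phenyl]-3,7-dimethyl-3-(trimethylsilyloxy)oct-6-en-1-one F5.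
   - TBAF buffered with AcOH (THF, 0 °C) would remove the three silyl groups to give 13.

2. Step 6 (ester cleavage and desilylation). What may go wrong is retro-aldol cleavage, loss of the silyloxy group by elimination with oxa-Michael closure to a chromanone during the basic methanolysis, or sluggish cleavage of the hindered ester. The fallback inverts the order and avoids base; it sets out from 11 and comes back at 13.
   - The silyl groups would be removed first (citric acid, MeOH, 23 °C) to give 2-bromo-4-hydroxy-5-[(R)-3-hydroxy-3,7-dimethyloct-6-enoyl]phenyl (R)-3-hydroxy-3,7-dimethyloct-6-enoate F6.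
   - The aryl ester would then be hydrolysed by an esterase (pig liver esterase, pH 7 phosphate buffer/acetone, 30 °C), which would give 13 and return acid 5.

3. Step 3 (bis-esterification). What may go wrong is β-lactone formation or self-condensation of the activated β-hydroxy acid, or incomplete acylation of the second, hindered bromophenol. The fallback protects first and acylates with an acid chloride; it sets out from 5 and comes back at 8, so that 7 is skipped.
   - Acid 5 would be persilylated (TMSCl, Et3N, CH2Cl2) to trimethylsilyl (R)-3,7-dimethyl-3-(trimethylsilyloxy)oct-6-enoate F7.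
   - F7 would be converted under neutral conditions ((COCl)2, catalytic DMF, CH2Cl2, 0 °C) into (R)-3,7-dimethyl-3-(trimethylsilyloxy)oct-6-enoyl chloride F8.
   - F8 (2.2 equiv) would acylate 6 (pyridine, DMAP, CH2Cl2, 0 °C) to give 8 directly.

**Further compounds**
F1 | step 5 | (R)-3-hydroxy-N-methoxy-N,3,7-trimethyloct-6-enamide | CON(C)C(=O)C[C@](C)(O)CCC=C(C)C
F2 | step 5 | (R)-N-methoxy-N,3,7-trimethyl-3-(trimethylsilyloxy)oct-6-enamide | CON(C)C(=O)C[C@](C)(O[Si](C)(C)C)CCC=C(C)C
F3 | step 5 | 1,4-dibromo-2,5-bis(tert-butyldimethylsilyloxy)benzene | CC(C)(C)[Si](C)(C)Oc1cc(Br)c(O[Si](C)(C)C(C)(C)C)cc1Br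
F4 | step 5 | [4-bromo-2,5-bis(tert-butyldimethylsilyloxy)phenyl]lithium | CC(C)(C)[Si](C)(C)Oc1cc(Br)c(O[Si](C)(C)C(C)(C)C)cc1[Li]
F5 | step 5 | (R)-1-[4-bromo-2,5-bis(tert-butyldimethylsilyloxy)phenyl]-3,7-dimethyl-3-(trimethylsilyloxy)oct-6-en-1-one | CC(C)=CCC[C@@](C)(O[Si](C)(C)C)CC(=O)c1cc(O[Si](C)(C)C(C)(C)C)c(Br)cc1O[Si](C)(C)C(C)(C)C
F6 | step 6 | 2-bromo-4-hydroxy-5-[(R)-3-hydroxy-3,7-dimethyloct-6-enoyl]phenyl (R)-3-hydroxy-3,7-dimethyloct-6-enoate | CC(C)=CCC[C@@](C)(O)CC(=O)c1cc(OC(=O)C[C@](C)(O)CCC=C(C)C)c(Br)cc1O
F7 | step 3 | trimethylsilyl (R)-3,7-dimethyl-3-(trimethylsilyloxy)oct-6-enoate | C[Si](C)(C)OC(=O)C[C@](C)(O[Si](C)(C)C)CCC=C(C)C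
F8 | step 3 | (R)-3,7-dimethyl-3-(trimethylsilyloxy)oct-6-enoyl chloride | O=C(Cl)C[C@](C)(O[Si](C)(C)C)CCC=C(C)C
A1 | direct plan | (R)-(−)-linalool | CC(C)=CCC[C@@](C)(O)C=C
A2 | direct plan | (R)-5,9-dimethyl-5-(triethylsilyloxy)dec-8-en-1-yn-3-one | CC(C)=CCC[C@@](C)(O[Si](CC)(CC)CC)CC(=O)C#C
A3 | direct plan | 4-bromo-2-(tert-butyldimethylsilyloxy)furan | CC(C)(C)[Si](C)(C)Oc1cc(Br)co1
A4 | direct plan | (R)-1-[4-bromo-2-(tert-butyldimethylsilyloxy)-5-hydroxyphenyl]-3,7-dimethyl-3-(triethylsilyloxy)oct-6-en-1-one | CC(C)=CCC[C@@](C)(O[Si](CC)(CC)CC)CC(=O)c1cc(O)c(Br)cc1O[Si](C)(C)C(C)(C)C
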